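**Plan**
- **Cuts:** In ring A (the furan-2,5-dione bearing CH2OH) and ring B (the furan-2,5-dione bearing the 2-oxohexyl group), both C(alkene)–C(=O) bonds and the acyl–O–acyl bridge are cut. Each ring then falls back to an internal alkyne plus CO2 plus CO.
- **Further cuts:** The C(sp)–CH2 bond to a 2-methylenehexyl group (its C=CH2 masks the ketone), the ring B alkyne itself (aldehyde homologation), and the CH–CH2 bond at the stereocentre (enolate alkylation).
- **Enabling feature:** Each ring is a tetrasubstituted C=C whose two cis carbonyl carbons are joined through one ring O. This C4O3 unit is locally symmetric, so the orientation in which CO2 and CO are taken up does not matter. Only the stereogenic CH and one CH2 lie between the rings, so the parent is a 1,5-diyne that cannot cyclometalate on itself.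
- **Forward order:** The open chain is joined first (alkylation, homologation, allylation). Rings A and B then arise together in one flask, and ozonolysis and desilylation finish the route.
- **Stereochemistry:** The single (R) centre comes from an Evans alkylation directed by (S)-4-benzyl-1,3-oxazolidin-2-one and is only carried along afterwards.

Key step: step 11

Assumption: the target is taken to be isolable as drawn, that is, as the open hydroxymethyl anhydride and the non-conjugated ketone, not as a lactone acid or an enol tautomer.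

Step 1
Reactants: 1 but-2-yne-1,4-diol
Product: 2 4-(tert-butyldimethylsilyloxy)but-2-yn-1-ol
Conditions: TBSCl (1 equiv), imidazole, 1 (3 equiv), DMF, 0 °C to rt
Reagents that add atoms: tert-butyldimethylsilyl chloride (TBSCl), CC(C)(C)[Si](C)(C)Cl
Why: Silyl ether formation on a symmetric diol used in excess should stop largely at the mono-ether, and unreacted 1 is washed out with water.

Step 2
Reactants: 2 4-(tert-butyldimethylsilyloxy)but-2-yn-1-ol
Product: 3 [(4-bromobut-2-yn-1-yl)oxy](tert-butyl)dimethylsilane
Conditions: CBr4, PPh3, CH2Cl2, 0 °C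
Reagents that add atoms: carbon tetrabromide, BrC(Br)(Br)Br
Why: The Appel bromination converts the primary propargylic alcohol into the bromide under neutral conditions that leave the silyl ether alone.

Step 3
Reactants: 4 (S)-4-benzyl-1,3-oxazolidin-2-one; 5 heptanoyl chloride
Product: 6 (S)-4-benzyl-3-heptanoyl-1,3-oxazolidin-2-one
Conditions: Et3N, DMAP (10 mol %), CH2Cl2, 0 °C to rt
Reagents that add atoms: none
Why: DMAP-catalysed N-acylation of the oxazolidinone with the acid chloride installs the Evans auxiliary.

Step 4
Reactants: 6 (S)-4-benzyl-3-heptanoyl-1,3-oxazolidin-2-one; 3 [(4-bromobut-2-yn-1-yl)oxy](tert-butyl)dimethylsilane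
Product: 8 (S)-4-benzyl-3-[(R)-6-(tert-butyldimethylsilyloxy)-2-pentylhex-4-ynoyl]-1,3-oxazolidin-2-one, via sodium (Z)-enolate 7 (not isolated)
Conditions: NaN(SiMe3)2, THF, −78 °C; then 3, −78 to −40 °C
Reagents that add atoms: sodium bis(trimethylsilyl)amide, [Na+].C[Si](C)(C)[N-][Si](C)(C)C (sodium, held in 7 only)
Why: Evans asymmetric alkylation, in which the sodium-chelated (Z)-enolate 7 should take up the reactive propargylic bromide on the face away from the benzyl group and so set the (R) centre of the target.

Step 5
Reactants: 8 (S)-4-benzyl-3-[(R)-6-(tert-butyldimethylsilyloxy)-2-pentylhex-4-ynoyl]-1,3-oxazolidin-2-one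
Product: 9 (R)-6-(tert-butyldimethylsilyloxy)-2-pentylhex-4-yn-1-ol
Conditions: LiBH4, MeOH (1 equiv), THF, 0 °C
Reagents that add atoms: none
Why: Reductive cleavage of the N-acyl oxazolidinone with LiBH4 gives the primary alcohol and frees the auxiliary without touching the stereocentre, the alkyne or the silyl ether.

Step 6
Reactants: 9 (R)-6-(tert-butyldimethylsilyloxy)-2-pentylhex-4-yn-1-ol
Product: 10 (R)-6-(tert-butyldimethylsilyloxy)-2-pentylhex-4-ynal
Conditions: Dess–Martin periodinane, CH2Cl2, 0 °C to rt
Reagents that add atoms: none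
Why: The Dess–Martin oxidation runs under nearly neutral conditions, so the α-branched aldehyde should form without epimerisation, and it is used at once.

Step 7
Reactants: 10 (R)-6-(tert-butyldimethylsilyloxy)-2-pentylhex-4-ynal
Product: 11 (R)-tert-butyl[(5-ethynyldec-2-yn-1-yl)oxy]dimethylsilane
Conditions: dimethyl (1-diazo-2-oxopropyl)phosphonate, K2CO3, MeOH, 0 °C to rt
Reagents that add atoms: dimethyl (1-diazo-2-oxopropyl)phosphonate (Ohira–Bestmann reagent), CC(=O)C(=[N+]=[N-])P(=O)(OC)OC
Why: In the Ohira–Bestmann variant of the Seyferth–Gilbert homologation, the diazomethylphosphonate anion made in situ olefinates the aldehyde and the diazoalkene loses N2 with a 1,2-H shift to the terminal alkyne, with mild carbonate base at low temperature chosen to keep the α-centre intact.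

Step 8
Reactants: 12 prop-2-yn-1-ol; 13 n-butylmagnesium chloride
Product: 15 2-methylenehexan-1-ol, via oxamagnesacycle 14 (not isolated)
Conditions: n-BuMgCl (2.5 equiv), CuI (10 mol %), Et2O, −10 °C to rt; then aq NH4Cl
Reagents that add atoms: none
Why: Copper-catalysed, alkoxide-directed carbomagnesiation of propargyl alcohol places butyl on the internal alkyne carbon and magnesium on the terminal one (14), and protonolysis gives the 2-substituted allyl alcohol.

Step 9
Reactants: 15 2-methylenehexan-1-ol
Product: 16 2-(bromomethyl)hex-1-ene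
Conditions: PBr3 (0.4 equiv), Et2O, 0 °C
Reagents that add atoms: phosphorus tribromide, BrP(Br)Br
Why: PBr3 bromination of a primary allylic alcohol, in which direct and allylic displacement give the same bromide because both allyl termini are CH2.

Step 10
Reactants: 11 (R)-tert-butyl[(5-ethynyldec-2-yn-1-yl)oxy]dimethylsilane; 16 2-(bromomethyl)hex-1-ene
Product: 17 (R)-tert-butyl[(9-butyl-5-pentyldec-9-ene-2,6-diyn-1-yl)oxy]dimethylsilane
Conditions: CuI (10 mol %), n-Bu4NI (10 mol %), K2CO3, DMF, rt
Reagents that add atoms: none
Why: Copper-catalysed allylation of the terminal alkyne through its copper acetylide gives the skipped enyne under a weak base that cannot touch the propargylic stereocentre, and the degenerate allyl termini remove any regiochemical issue.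

Step 11
Reactants: 17 (R)-tert-butyl[(9-butyl-5-pentyldec-9-ene-2,6-diyn-1-yl)oxy]dimethylsilane
Product: 19 3-[(R)-1-{4-[(tert-butyldimethylsilyloxy)methyl]-2,5-dioxo-2,5-dihydrofuran-3-yl}heptan-2-yl]-4-(2-methylenehexyl)furan-2,5-dione, via bis-nickelalactone 18 (not isolated)
Conditions: Ni(cod)2 (2.4 equiv), TMEDA (5 equiv), CO2 (1 atm), THF, slow addition of 17, −20 °C to rt; then CO (1 atm), 0 °C to rt; filtration through a short silica pad
Reagents that add atoms: carbon dioxide, O=C=O; carbon monoxide, [C-]#[O+]; held in 18 only: Ni(cod)2, C1=CCCC=CCC1.C1=CCCC=CCC1.[Ni]; TMEDA, CN(C)CCN(C)C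
Why: Each alkyne binds zerovalent nickel and couples oxidatively with CO2 to a five-membered oxanickelacyclopentenone (18) that holds the vinyl–Ni carbon and the carboxylate cis; CO then inserts into the Ni–C(sp2) bond, which makes the remaining ring-carbon-to-carbonyl bond, and the six-membered acyl nickel carboxylate collapses by reductive elimination to the furan-2,5-dione while nickel leaves as Ni(CO)4. The closest known reaction type is the oxidative coupling of dialkylalkynes with CO2 at TMEDA-ligated zerovalent nickel and the carbonylation of the resulting nickelalactones to dialkylmaleic anhydrides, used here twice in one flask. Rings A and B both close by contraction of a six-membered nickelacycle (reductive elimination) and not by an open-chain attack, so the cis geometry that closure needs is built in by the metallacycle. No stereocentre is made, and the (R) centre is a spectator whose C–H is not acidic in 17 and meets only the weak base TMEDA for a short time in 19. Regioselectivity is not needed, because either orientation of CO2 and CO on an alkyne gives the same locally symmetric anhydride, so all regioisomers of 18 converge on 19. Chemoselectivity rests on the substrate: the two-carbon spacer between the alkynes would force a cyclobutane-fused nickelacycle or pyrone and so shuts off diyne cyclometalation, the unactivated 1,1-disubstituted alkene does not couple with CO2, the silyl ether is too poor a leaving group to ionise, and excess CO keeps zerovalent nickel from re-entering the anhydrides.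

Step 12
Reactants: 19 3-[(R)-1-{4-[(tert-butyldimethylsilyloxy)methyl]-2,5-dioxo-2,5-dihydrofuran-3-yl}heptan-2-yl]-4-(2-methylenehexyl)furan-2,5-dione
Product: 21 3-[(R)-1-{4-[(tert-butyldimethylsilyloxy)methyl]-2,5-dioxo-2,5-dihydrofuran-3-yl}heptan-2-yl]-4-(2-oxohexyl)furan-2,5-dione, via ozonide 20 (not isolated)
Conditions: O3, CH2Cl2, −78 °C; then Me2S, −78 °C to rt
Reagents that add atoms: ozone, [O-][O+]=O
Why: In this ozonolysis with reductive work-up, electrophilic ozone should attack only the electron-rich 1,1-disubstituted alkene and not the two tetrasubstituted ring alkenes that each carry two acyl groups, and Me2S reduces ozonide 20 to the ketone under neutral conditions.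

Step 13
Reactants: 21 3-[(R)-1-{4-[(tert-butyldimethylsilyloxy)methyl]-2,5-dioxo-2,5-dihydrofuran-3-yl}heptan-2-yl]-4-(2-oxohexyl)furan-2,5-dione
Product: 22 3-{(R)-1-[4-(hydroxymethyl)-2,5-dioxo-2,5-dihydrofuran-3-yl]heptan-2-yl}-4-(2-oxohexyl)furan-2,5-dione (target)
Conditions: HF·pyridine, THF, 0 °C to rt (polyethylene vessel)
Reagents that add atoms: none
Why: Fluoride-induced cleavage of the primary TBS ether in an acidic medium avoids base at the enolisable CH2 and at the stereocentre, and both anhydrides should tolerate HF·pyridine.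

**Compound list**
1 | but-2-yne-1,4-diol | OCC#CCO | starting material
2 | 4-(tert-butyldimethylsilyloxy)but-2-yn-1-ol | OCC#CCO[Si](C)(C)C(C)(C)C | intermediate
3 | [(4-bromobut-2-yn-1-yl)oxy](tert-butyl)dimethylsilane | BrCC#CCO[Si](C)(C)C(C)(C)C | intermediate
4 | (S)-4-benzyl-1,3-oxazolidin-2-one | O=C1N[C@@H](Cc2ccccc2)CO1 | starting material
5 | heptanoyl chloride | CCCCCCC(=O)Cl | starting material
6 | (S)-4-benzyl-3-heptanoyl-1,3-oxazolidin-2-one | CCCCCCC(=O)N1[C@@H](Cc2ccccc2)COC1=O | intermediate
7 | sodium (Z)-enolate of 6 (not isolated) | CCCCC/C=C(\[O-])N1[C@@H](Cc2ccccc2)COC1=O.[Na+] | intermediate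
8 | (S)-4-benzyl-3-[(R)-6-(tert-butyldimethylsilyloxy)-2-pentylhex-4-ynoyl]-1,3-oxazolidin-2-one | CCCCC[C@H](CC#CCO[Si](C)(C)C(C)(C)C)C(=O)N1[C@@H](Cc2ccccc2)COC1=O | intermediate
9 | (R)-6-(tert-butyldimethylsilyloxy)-2-pentylhex-4-yn-1-ol | CCCCC[C@H](CC#CCO[Si](C)(C)C(C)(C)C)CO | intermediate
10 | (R)-6-(tert-butyldimethylsilyloxy)-2-pentylhex-4-ynal | CCCCC[C@H](CC#CCO[Si](C)(C)C(C)(C)C)C=O | intermediate
11 | (R)-tert-butyl[(5-ethynyldec-2-yn-1-yl)oxy]dimethylsilane | CCCCC[C@H](CC#CCO[Si](C)(C)C(C)(C)C)C#C | intermediate
12 | prop-2-yn-1-ol | C#CCO | starting material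
13 | n-butylmagnesium chloride | CCCC[Mg]Cl | starting material
14 | 4-butyl-2,5-dihydro-1,2-oxamagnesole (oxamagnesacycle, not isolated) | CCCCC1=C[Mg]OC1 | intermediate
15 | 2-methylenehexan-1-ol | CCCCC(=C)CO | intermediate
16 | 2-(bromomethyl)hex-1-ene | CCCCC(=C)CBr | intermediate
17 | (R)-tert-butyl[(9-butyl-5-pentyldec-9-ene-2,6-diyn-1-yl)oxy]dimethylsilane | CCCCC[C@H](CC#CCO[Si](C)(C)C(C)(C)C)C#CCC(=C)CCCC | intermediate
18 | bis(oxanickelacyclopentenone) of 17, one TMEDA on each nickel, drawn as one of the converging regioisomers (not isolated) | CCCCC[C@H](CC1=C(CO[Si](C)(C)C(C)(C)C)C(=O)O[Ni]1)C1=C(CC(=C)CCCC)C(=O)O[Ni]1.CN(C)CCN(C)C.CN(C)CCN(C)C | intermediate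
19 | 3-[(R)-1-{4-[(tert-butyldimethylsilyloxy)methyl]-2,5-dioxo-2,5-dihydrofuran-3-yl}heptan-2-yl]-4-(2-methylenehexyl)furan-2,5-dione | CCCCC[C@H](CC1=C(CO[Si](C)(C)C(C)(C)C)C(=O)OC1=O)C1=C(CC(=C)CCCC)C(=O)OC1=O | intermediate
20 | 1,2,4-trioxolane (ozonide) of 19, both epimers at the trioxolane carbon (not isolated) | CCCCC[C@H](CC1=C(CO[Si](C)(C)C(C)(C)C)C(=O)OC1=O)C1=C(CC2(CCCC)OCOO2)C(=O)OC1=O | intermediate
21 | 3-[(R)-1-{4-[(tert-butyldimethylsilyloxy)methyl]-2,5-dioxo-2,5-dihydrofuran-3-yl}heptan-2-yl]-4-(2-oxohexyl)furan-2,5-dione | CCCCC[C@H](CC1=C(CO[Si](C)(C)C(C)(C)C)C(=O)OC1=O)C1=C(CC(=O)CCCC)C(=O)OC1=O | intermediate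
22 | 3-{(R)-1-[4-(hydroxymethyl)-2,5-dioxo-2,5-dihydrofuran-3-yl]heptan-2-yl}-4-(2-oxohexyl)furan-2,5-dione | CCCCC[C@H](CC1=C(CO)C(=O)OC1=O)C1=C(CC(=O)CCCC)C(=O)OC1=O | target

**Totals**
Total step count: 13.
Longest linear sequence: 10 steps (steps 1, 2, 4–7 and 10–13).

**Steps most likely to fail**

Step 11.
- **What may go wrong:** The alkynes may oligomerise at zerovalent nickel before CO2 is taken up. Coupling may be sluggish at the alkyne next to the branched centre. The nickelalactone may lose CO2 again when CO is admitted.
- **Fallback:** The route sets out from 17 and separates carbonylation from ring closure. A catalytic oxidative bis-methoxycarbonylation with divalent palladium (PdCl2, CuCl2, NaOAc, CO, MeOH, rt) would add two ester groups syn across each alkyne and give the tetramethyl (Z,Z)-bis-maleate F1. Saponification (LiOH, THF–H2O) and acidification would give the bis-maleic tetra-acid F2. Its dialkylmaleic acid units lose water spontaneously, and the route is rejoined at 19.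

Step 7.
- **What may go wrong:** The α-branched aldehyde may epimerise under methoxide or carbonate before it is olefinated. The silyl group may be partly lost in basic methanol.
- **Fallback:** A Corey–Fuchs sequence sets out from 10. CBr4 and PPh3 (CH2Cl2, 0 °C, no base) would give the 1,1-dibromoalkene F3. n-BuLi (2 equiv, THF, −78 °C) would convert it by bromine–lithium exchange and rearrangement into the lithium acetylide F4. An aqueous quench of F4 comes back to the route at 11.

Step 13.
- **What may go wrong:** Pyridine or fluoride may cause enolisation and self-condensation at the CH2 between ring B and the ketone. The freed hydroxyl may transfer to an anhydride carbonyl during a long reaction.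
- **Fallback:** The order of unmasking is changed, setting out from 19. The silyl ether is removed first, while no ketone is present (aq HF, MeCN, 0 °C), to give the hydroxymethyl alkene F5. Ozonolysis (O3, CH2Cl2, −78 °C; then Me2S) through the ozonide F6 then becomes the last, neutral step and comes back to the route at 22.

Further compounds
F1 | step 11 | tetramethyl (Z,Z)-bis-maleate from 17, (R), two cis CO2Me groups on each former alkyne | CCCCC[C@H](C/C(C(=O)OC)=C(\CO[Si](C)(C)C(C)(C)C)C(=O)OC)/C(C(=O)OC)=C(\CC(=C)CCCC)C(=O)OC
F2 | step 11 | bis-maleic tetra-acid from F1, (R), (Z,Z) | CCCCC[C@H](C/C(C(=O)O)=C(\CO[Si](C)(C)C(C)(C)C)C(=O)O)/C(C(=O)O)=C(\CC(=C)CCCC)C(=O)O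
F3 | step 7 | (R)-tert-butyl{[5-(2,2-dibromoethenyl)dec-2-yn-1-yl]oxy}dimethylsilane | CCCCC[C@H](CC#CCO[Si](C)(C)C(C)(C)C)C=C(Br)Br
F4 | step 7 | lithium acetylide of 11 | CCCCC[C@H](CC#CCO[Si](C)(C)C(C)(C)C)C#C[Li]
F5 | step 13 | 3-{(R)-1-[4-(hydroxymethyl)-2,5-dioxo-2,5-dihydrofuran-3-yl]heptan-2-yl}-4-(2-methylenehexyl)furan-2,5-dione | CCCCC[C@H](CC1=C(CO)C(=O)OC1=O)C1=C(CC(=C)CCCC)C(=O)OC1=O
F6 | step 13 | 1,2,4-trioxolane (ozonide) of F5, both epimers at the trioxolane carbon | CCCCC[C@H](CC1=C(CO)C(=O)OC1=O)C1=C(CC2(CCCC)OCOO2)C(=O)OC1=O
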